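**Retrosynthetic overview**
1. The last C–C bond (C2′=C3′) is made by cross-metathesis of a C2-allyl chroman with 2-methylbut-3-en-2-ol; just before that, the C3 acetate and the absolute configuration come from a lipase acetylation of the racemic cis-3-hydroxy-2-allyl chroman.
2. The allyl alcohol is unmasked (DIBAL-H, then Wittig) from a cis-fused γ-lactone O3–C(=O)–C1′; this temporary ring fixes O3 cis to C1′ and is reachable from either C2 epimer by reversible oxa-Michael chemistry.
3. The lactone comes from a 3-acetoxychroman-2-acetate whose pyran ring is cut at C4–C4a and C3–C2: an aryl iodide carrying an O-bound β-aryloxycrotonate plus vinyl acetate, joined in one radical chain (formal [4+2]).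
4. Enabling feature: C2 is a tertiary ether carbon (O1, CH3) whose neighbour C1′ can carry a carbonyl, so O1–C2(CH3)=C1′–CO2Me is a β-aryloxyacrylate that accepts a radical at C2. C3 bears oxygen, so the radical formed when the C4a aryl radical (ortho to O1) adds to vinyl acetate is exactly the C4–C3(O) unit.
5. Ring order: benzene ring bought (methyl 4-hydroxy-3-iodobenzoate); pyran ring in step 2; temporary lactone ring in step 3, opened again in steps 4 and 5.

Key step: step 2

Assumption: the lipase is taken to follow the usual empirical size model for secondary alcohols (quaternary C2 large, ring CH2 C4 medium) and so to acetylate the (3R)-alcohol; with the opposite preference the recovered alcohol would be the one to acetylate chemically.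

Step 1
Reactants: 1 methyl 4-hydroxy-3-iodobenzoate; 2 methyl but-2-ynoate
Product: 3 methyl 3-iodo-4-{[(2E)-4-methoxy-4-oxobut-2-en-2-yl]oxy}benzoate
Conditions: K2CO3 (0.5 equiv), DMF, 60 °C
Reagents that add atoms: methyl but-2-ynoate (2), CC#CC(=O)OC
Why: Base-mediated oxa-Michael addition of the phenoxide to the ynoate should give the β-aryloxycrotonate, the reversible addition favouring the (E)-isomer; the alkene geometry is not critical because C2 becomes sp3 in step 2.

Step 2
Reactants: 3 methyl 3-iodo-4-{[(2E)-4-methoxy-4-oxobut-2-en-2-yl]oxy}benzoate; 4 vinyl acetate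
Product: 6 methyl 3-acetoxy-2-(2-methoxy-2-oxoethyl)-2-methyl-3,4-dihydro-2H-chromene-6-carboxylate (racemic; both C2/C3 diastereomers), via α-acetoxyalkyl radical 5 (not isolated)
Conditions: vinyl acetate (20 equiv, ca. 2 M), Bu3SnH (1.3 equiv) + AIBN (0.2 equiv) by syringe pump, PhH, reflux (ca. 75 °C)
Reagents that add atoms: vinyl acetate (4), C=COC(C)=O
Why: Proposed new method: Bu3Sn• abstracts iodine from 3, the aryl σ-radical at C4a adds to the CH2 terminus of vinyl acetate (Meerwein-type aryl radical addition) to give the nucleophilic α-acetoxyalkyl radical 5, C3 of which attacks C2, the β-carbon of the β-aryloxycrotonate, and the resulting α-ester radical at C1′ abstracts hydrogen from Bu3SnH, so that C4–C4a and C3–C2 form in one chain sequence. The closest known reaction types are the addition of aryl radicals to vinyl acetate and the cyclisation of alkyl and α-oxygenated radicals onto β-alkoxyacrylates (β-methyl-substituted ones included) used to make cyclic ethers; what is new is their coupling into an intermolecular/intramolecular annulation on an ortho-iodoaryl enol ether. The pyran ring closes 6-exo-trig, the competing modes of the aryl radical on its own enoate being 4-exo and 5-endo and therefore slow. C2 and C3 arise without absolute control (racemate) and with a diastereomer ratio on which the route does not depend, since step 3 converges both diastereomers through the cis-fused lactone and step 6 selects the enantiomer. The step needs chemoselectivity (capture of the aryl radical by vinyl acetate instead of 1,5-hydrogen transfer from the C2 methyl group or direct reduction, secured by ca. 2 M vinyl acetate and slow addition of Bu3SnH) and regioselectivity (CH2 attack on vinyl acetate gives the O-stabilised radical; attack at C2 and not C1′ is secured by the ester on C1′ and the six-membered transition state).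

Step 3
Reactants: 6 methyl 3-acetoxy-2-(2-methoxy-2-oxoethyl)-2-methyl-3,4-dihydro-2H-chromene-6-carboxylate
Product: 9 methyl (3aR*,9aR*)-3a-methyl-2-oxo-3,3a,9,9a-tetrahydro-2H-furo[3,2-b]chromene-7-carboxylate (racemic cis-fused lactone), via hydroxy diester 7 (not isolated), via butenolide phenol 8 (not isolated)
Conditions: K2CO3 (0.2 equiv), MeOH, 23 °C; evaporate; then DBU (0.1 equiv), PhMe, 90 °C
Reagents that add atoms: none
Why: Methanolysis frees the C3 hydroxyl and the cis-diastereomer lactonises directly, while the trans-diastereomer should equilibrate under catalytic base by E1cB ring opening (retro-oxa-Michael with aryloxide as leaving group), lactonisation to butenolide 8 and oxa-Michael re-closure, which can only give the cis-fused lactone because the phenol is tethered through C4 to one face of the butenolide; this is the known base-mediated thermodynamic equilibration of oxa-Michael adducts combined with γ-lactonisation, and it sets C2 relative to C3.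

Step 4
Reactants: 9 methyl (3aR*,9aR*)-3a-methyl-2-oxo-3,3a,9,9a-tetrahydro-2H-furo[3,2-b]chromene-7-carboxylate
Product: 10 methyl (3aR*,9aR*)-2-hydroxy-3a-methyl-3,3a,9,9a-tetrahydro-2H-furo[3,2-b]chromene-7-carboxylate (racemic lactol; anomers)
Conditions: iBu2AlH (DIBAL-H, 1.1 equiv), CH2Cl2, −78 °C; aq. potassium sodium tartrate (KNaC4H4O6)
Reagents that add atoms: none
Why: Partial reduction of a γ-lactone to the lactol via the stable tetrahedral aluminium alkoxide at −78 °C, the lactone carbonyl being more electrophilic than the donor-substituted para-alkoxybenzoate ester when one equivalent of hydride is used.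

Step 5
Reactants: 10 methyl (3aR*,9aR*)-2-hydroxy-3a-methyl-3,3a,9,9a-tetrahydro-2H-furo[3,2-b]chromene-7-carboxylate
Product: 11 methyl (2R*,3R*)-3-hydroxy-2-methyl-2-(prop-2-en-1-yl)-3,4-dihydro-2H-chromene-6-carboxylate (racemic)
Conditions: Ph3PCH3Br (2.5 equiv), KN(SiMe3)2 (2.4 equiv), THF, 0 °C; then 10, −78 → 0 °C
Reagents that add atoms: methyltriphenylphosphonium bromide, C[P+](c1ccccc1)(c1ccccc1)c1ccccc1.[Br-]
Why: Wittig methylenation of the open hydroxy-aldehyde form of the lactol gives the C2 allyl group and frees the C3 hydroxyl; the non-stabilised ylide adds to the aldehyde much faster than it enolises it or attacks the aryl ester (as in Wittig couplings of chroman-2-ylacetaldehydes), so C2 and C3 are not touched.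

Step 6
Reactants: 11 methyl (2R*,3R*)-3-hydroxy-2-methyl-2-(prop-2-en-1-yl)-3,4-dihydro-2H-chromene-6-carboxylate; 4 vinyl acetate
Product: 12 methyl (2R,3R)-3-(acetyloxy)-2-methyl-2-(prop-2-en-1-yl)-3,4-dihydro-2H-chromene-6-carboxylate
Conditions: immobilised Burkholderia cepacia lipase (a lipase), vinyl acetate (5 equiv), MTBE, 40 °C, stopped near half conversion
Reagents that add atoms: vinyl acetate (4), C=COC(C)=O
Why: Lipase-catalysed transesterification (kinetic resolution of a secondary alcohol, made irreversible by tautomerisation of vinyl alcohol to acetaldehyde) should acetylate the (3R)-enantiomer, in which the quaternary C2 is the large and C4 the medium substituent, so that 12 carries the target's acetate and configuration and the unreacted (2S,3S)-alcohol is removed by chromatography.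

Step 7
Reactants: 12 methyl (2R,3R)-3-(acetyloxy)-2-methyl-2-(prop-2-en-1-yl)-3,4-dihydro-2H-chromene-6-carboxylate; 13 2-methylbut-3-en-2-ol
Product: 14 methyl (2R,3R)-3-(acetyloxy)-2-[(2E)-4-hydroxy-4-methylpent-2-en-1-yl]-2-methyl-3,4-dihydro-2H-chromene-6-carboxylate (CNP0075640.1)
Conditions: 13 (5 equiv), second-generation Hoveyda–Grubbs catalyst RuCl2(H2IMes)(=CH-C6H4-2-OiPr) (5 mol %), CH2Cl2, 40 °C
Reagents that add atoms: 2-methylbut-3-en-2-ol (13), C=CC(C)(C)O
Why: Olefin cross-metathesis of the terminal allyl group with an excess of the tertiary allylic alcohol, which does not homodimerise readily, should give the (E)-disubstituted alkene under thermodynamic control, while the acetate, the ester and both stereocentres are inert to the ruthenium carbene.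

**Compound list**
1 | methyl 4-hydroxy-3-iodobenzoate | COC(=O)c1ccc(O)c(I)c1 | starting material
2 | methyl but-2-ynoate | CC#CC(=O)OC | starting material
3 | methyl 3-iodo-4-{[(2E)-4-methoxy-4-oxobut-2-en-2-yl]oxy}benzoate | COC(=O)/C=C(\C)Oc1ccc(cc1I)C(=O)OC | intermediate
4 | vinyl acetate | C=COC(C)=O | starting material
5 | α-acetoxyalkyl radical formed from the C4a aryl radical and vinyl acetate (not isolated) | COC(=O)/C=C(\C)Oc1ccc(cc1C[CH]OC(C)=O)C(=O)OC | intermediate
6 | methyl 3-acetoxy-2-(2-methoxy-2-oxoethyl)-2-methyl-3,4-dihydro-2H-chromene-6-carboxylate (racemic, both C2/C3 diastereomers, no configuration assigned) | COC(=O)CC1(C)Oc2ccc(cc2CC1OC(C)=O)C(=O)OC | intermediate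
7 | methyl 3-hydroxy-2-(2-methoxy-2-oxoethyl)-2-methyl-3,4-dihydro-2H-chromene-6-carboxylate (racemic, both diastereomers; not isolated) | COC(=O)CC1(C)Oc2ccc(cc2CC1O)C(=O)OC | intermediate
8 | methyl 4-hydroxy-3-[(3-methyl-5-oxo-2,5-dihydrofuran-2-yl)methyl]benzoate (racemic; not isolated) | COC(=O)c1ccc(O)c(c1)CC1OC(=O)C=C1C | intermediate
9 | methyl (3aR*,9aR*)-3a-methyl-2-oxo-3,3a,9,9a-tetrahydro-2H-furo[3,2-b]chromene-7-carboxylate (racemic cis-fused lactone; the enantiomer drawn is the one carried on) | COC(=O)c1ccc2c(c1)C[C@H]3OC(=O)C[C@@]3(C)O2 | intermediate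
10 | methyl (3aR*,9aR*)-2-hydroxy-3a-methyl-3,3a,9,9a-tetrahydro-2H-furo[3,2-b]chromene-7-carboxylate (racemic lactol, anomeric mixture) | COC(=O)c1ccc2c(c1)C[C@H]3OC(O)C[C@@]3(C)O2 | intermediate
11 | methyl (2R*,3R*)-3-hydroxy-2-methyl-2-(prop-2-en-1-yl)-3,4-dihydro-2H-chromene-6-carboxylate (racemic; the (2R,3R) enantiomer is drawn) | COC(=O)c1ccc2c(c1)C[C@@H](O)[C@@](C)(CC=C)O2 | intermediate
12 | methyl (2R,3R)-3-(acetyloxy)-2-methyl-2-(prop-2-en-1-yl)-3,4-dihydro-2H-chromene-6-carboxylate | COC(=O)c1ccc2c(c1)C[C@@H](OC(C)=O)[C@@](C)(CC=C)O2 | intermediate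
13 | 2-methylbut-3-en-2-ol | C=CC(C)(C)O | starting material
14 | methyl (2R,3R)-3-(acetyloxy)-2-[(2E)-4-hydroxy-4-methylpent-2-en-1-yl]-2-methyl-3,4-dihydro-2H-chromene-6-carboxylate (CNP0075640.1) | COC(=O)c1ccc2c(c1)C[C@@H](OC(C)=O)[C@@](C)(C/C=C/C(C)(C)O)O2 | target

**Step count and risks**
Total step count: 7. Longest linear sequence: 7 steps (1 → 14).

Steps most likely to fail:

1. Step 2 (Proposed new method). The aryl radical may be quenched before it meets vinyl acetate (1,5-hydrogen transfer from the C2 methyl group, or reduction by Bu3SnH). The α-acetoxy radical or the cyclised α-ester radical may also telomerise with the excess vinyl acetate instead of cyclising or being reduced. The fallback forms the two bonds one after the other with known chemistry and sets out from 3. Suzuki–Miyaura coupling of 3 (Pd(dppf)Cl2, K3PO4, dioxane/H2O) with (E)-2-(2-ethoxyethenyl)-4,4,5,5-tetramethyl-1,3,2-dioxaborolane should give the aryl enol ether methyl 3-[(E)-2-ethoxyethenyl]-4-{[(2E)-4-methoxy-4-oxobut-2-en-2-yl]oxy}benzoate F1. Mild acid hydrolysis (aq. HCl, THF, 0 °C) of this more basic enol ether should give the arylacetaldehyde methyl 4-{[(2E)-4-methoxy-4-oxobut-2-en-2-yl]oxy}-3-(2-oxoethyl)benzoate F2. SmI2 with MeOH in THF should then close C3–C2 by reductive ketyl–olefin cyclisation onto the β-aryloxycrotonate (the established aldehyde/β-alkoxyacrylate cyclisation). This gives the hydroxy diester 7, where the route is rejoined at the base stage of step 3.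

2. Step 3. The C2 epimerisation may stay incomplete, or material may be lost through double-bond isomerisation of the butenolide, so that the trans-diastereomer does not converge on the lactone. The fallback sets out from 7, isolated after the K2CO3/MeOH stage, with its diastereomers separated by chromatography. The cis-diastereomer is lactonised with catalytic TsOH to 9. The trans-diastereomer is hydrolysed at the aliphatic ester only (LiOH, 1.05 equiv, THF/H2O, 0 °C) to the hydroxy acid [(2R*,3S*)-3-hydroxy-6-(methoxycarbonyl)-2-methyl-3,4-dihydro-2H-chromen-2-yl]acetic acid F3. Mitsunobu lactonisation of F3 (PPh3, DIAD, THF) closes the ring with inversion at C3, the carboxylate arm lying on the face opposite the hydroxyl, and returns to the route at 9.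

3. Step 6. Acyl transfer to the hindered C3 hydroxyl next to the quaternary C2 may be slow or poorly enantioselective. The fallback is a classical resolution and sets out from racemic 11. Esterification with (S)-2-methoxy-2-phenylacetic acid (DCC, DMAP, CH2Cl2) gives two diastereomeric esters: the (2R,3R)-alcohol (S)-2-methoxy-2-phenylacetate F4 and the (2S,3S)-alcohol (S)-2-methoxy-2-phenylacetate F5, separated by chromatography. Methanolysis of F4 (K2CO3, MeOH) gives the single-enantiomer alcohol methyl (2R,3R)-3-hydroxy-2-methyl-2-(prop-2-en-1-yl)-3,4-dihydro-2H-chromene-6-carboxylate F6. Acetylation of F6 (Ac2O, DMAP, pyridine) returns to the route at 12.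

Further compounds
F1 | step 2 | methyl 3-[(E)-2-ethoxyethenyl]-4-{[(2E)-4-methoxy-4-oxobut-2-en-2-yl]oxy}benzoate | CCO/C=C/c1cc(ccc1O/C(C)=C/C(=O)OC)C(=O)OC
F2 | step 2 | methyl 4-{[(2E)-4-methoxy-4-oxobut-2-en-2-yl]oxy}-3-(2-oxoethyl)benzoate | O=CCc1cc(ccc1O/C(C)=C/C(=O)OC)C(=O)OC
F3 | step 3 | [(2R*,3S*)-3-hydroxy-6-(methoxycarbonyl)-2-methyl-3,4-dihydro-2H-chromen-2-yl]acetic acid (racemic trans-hydroxy acid) | COC(=O)c1ccc2c(c1)C[C@H](O)[C@@](C)(CC(=O)O)O2
F4 | step 6 | methyl (2R,3R)-3-{[(2S)-2-methoxy-2-phenylacetyl]oxy}-2-methyl-2-(prop-2-en-1-yl)-3,4-dihydro-2H-chromene-6-carboxylate | COC(=O)c1ccc2c(c1)C[C@@H](OC(=O)[C@@H](OC)c1ccccc1)[C@@](C)(CC=C)O2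
F5 | step 6 | methyl (2S,3S)-3-{[(2S)-2-methoxy-2-phenylacetyl]oxy}-2-methyl-2-(prop-2-en-1-yl)-3,4-dihydro-2H-chromene-6-carboxylate | COC(=O)c1ccc2c(c1)C[C@H](OC(=O)[C@@H](OC)c1ccccc1)[C@](C)(CC=C)O2
F6 | step 6 | methyl (2R,3R)-3-hydroxy-2-methyl-2-(prop-2-en-1-yl)-3,4-dihydro-2H-chromene-6-carboxylate (single enantiomer) | COC(=O)c1ccc2c(c1)C[C@@H](O)[C@@](C)(CC=C)O2
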